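The ratio of impurity to free catalyst in the charge is 0.280, below one, and on the list of suspects one impurity removes one free catalyst for good. What survives, counted as a fraction of the starting material charged, is 7.20%, the working load. Product divided by this load gives turnovers per working catalyst.

in all of them: starting material 0.050 M; impurity 1.4 mM
- Sunday's: reagent 0.026 M; free catalyst 5 mM; run made earlier
- Friday's: reagent 0.10 M; free catalyst 5 mM; run made earlier
- flask: reagent 0.0525 M; free catalyst 5.0 mM; time 3.0 d

| run | time / d | product / % | catalyst intermediate D / % | starting material / % |
|---|---|---|---|---|
| Sunday's | 0.167 | 0 | 1 | 95 |
| Sunday's | 0.500 | 9 | 2 | 90 |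
| Sunday's | 0.833 | 13 | 3 | 82 |
| Sunday's | 1.25 | 18 | 3 | 79 |
| Sunday's | 1.67 | 27 | 1 | 70 |
| Sunday's | 2.50 | 39 | 2 | 60 |
| Sunday's | 3.00 | 42 | 0 | 55 |
| Friday's | 0.250 | 4 | 4 | 92 |
| Friday's | 0.333 | 8 | 7 | 89 |
| Friday's | 0.500 | 11 | 0 | 85 |
| Friday's | 0.833 | 19 | 0 | 74 |
| Friday's | 1.25 | 27 | 4 | 67 |
| Friday's | 2.08 | 48 | 5 | 47 |
| Friday's | 3.00 | 65 | 2 | 31 |

(standard deviation of a reading: 1.5 percentage points)

- on the list of suspects stand: reagent + free catalyst -> catalyst intermediate A; catalyst intermediate A -> catalyst intermediate B; starting material + catalyst intermediate B -> catalyst intermediate C; catalyst intermediate C -> by-product + catalyst intermediate D; catalyst intermediate D <-> catalyst intermediate E; catalyst intermediate E -> free catalyst + product; free catalyst + impurity -> spent catalyst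
- the reaction counts as stopped when no species that holds the starting material changes by six tenths of a point or more over the second half of the time

- why nothing more happens at 3.0 d, or that something still does (forward and back rates have come level / the reagent has run out first / all of the starting material has reacted / it is still moving / no working catalyst is left)
- amount of product at 3.0 d, in percent of the starting material charged
- amount of catalyst intermediate D at 3.0 d, in percent of the starting material charged
- amount of product if the flask were left three thousand times as long, in percent of the starting material charged

Sunday's run and Friday's run share this load and differ in reagent, and the flask's reagent lies between theirs. So Sunday's reading of 42% and Friday's reading of 65% at 3.00 d bracket the product, as 5.83 and 9.03 turnovers. Friday's reagent charge was 3.85 times Sunday's, yet its turnovers rose 1.55 times, so the curve flattens. If the curve flattens throughout this stretch, it stands above the straight chord between the two runs, which lifts the lower bound to about 50.2%. The upper bound stays. Drawing the reciprocal of turnovers straight against the reciprocal of reagent gives this reckoning's own figure, 55.4%. It may lean low: Sunday's limiting reagent covered 52.0% of the starting material, and Sunday's last product reading already stood at 80.8% of that amount.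

The forecast's central value stands inside the bracket and below that figure: 53% (47% to 59%), 2% of catalyst intermediate D, 100% eventually, and “so it is still moving”.

The flask gives 58.2% at 3.0 d, above the forecast, with 1.75% of catalyst intermediate D and 100% eventually, and it is still moving. At 1.50 d the spent catalyst stood at 28.0% of the catalyst charged, with impurity at 0%. On the working load, the flask made 8.08 turnovers.

    reagent + free catalyst → catalyst intermediate A (k = 16.0 /M/h)
    catalyst intermediate A → catalyst intermediate B (k = 8.00 /h)
    starting material + catalyst intermediate B → catalyst intermediate C (k = 20.0 /M/h)
    catalyst intermediate C → by-product + catalyst intermediate D (k = 0.720 /h)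
    catalyst intermediate D ⇌ catalyst intermediate E (K = 0.760, k = 0.910 /h)
    catalyst intermediate E → free catalyst + product (k = 0.890 /h)
    free catalyst + impurity → spent catalyst (k = 970 /M/h)

A neighbouring flask with 0.0030 M of free catalyst has a working load of 3.20%, so the same turnovers give 25.9%. Its computed product is 28.8%.

Readings and results were computed on assumed constants; scatter was added.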